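**Assumption:** the IMDA in Step 8 gives the desired trans-fused adduct as one separable diastereomer, alongside the cis-fused and other isomers. The stereocentre at C3 of the target comes from the chiral pool and sets the diene face.

## Retrosynthetic overview
- The target acid comes from Pinnick oxidation of the corresponding quaternary aldehyde.
- That aldehyde comes from a type-1 intramolecular Diels–Alder (IMDA) of a linear (E,E)-diene/(E)-2-methylenal polyene with a (Z)-alkene in the three-atom tether. This single step forms the cyclopentene and the cyclohexene together and sets C4, C7, C8 and C9.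
- The polyene comes from a Heck coupling of a (Z)-trisubstituted vinyl iodide with methacrolein.
- The vinyl iodide carries the central diene, built by Horner–Wadsworth–Emmons (HWE) coupling of an allylic phosphonate with commercial cinnamylideneacetone.
- The allylic phosphonate is made from (S)-TBS-Roche aldehyde by Stork–Zhao iodo-olefination, then Wittig chain extension. The Roche aldehyde is the only source of C3 chirality.

## Forward route

**Step 1**
- Reactants: 1 (S)-3-(TBSO)-2-methylpropanal; 2 n-propyltriphenylphosphonium bromide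
- Product: 3 tert-butyl{[(2R,3Z)-4-iodo-2-methylhex-3-en-1-yl]oxy}dimethylsilane
- Conditions: 2, NaHMDS, THF, −78 °C; then I2; then NaHMDS; then 1, HMPA, −78 °C → rt
- Reagents that add atoms: I2 (II)
- Why: Stork–Zhao–Wittig olefination of the α-iodo-ylide gives the Z-iodoalkene, with I cis to the chain. Cross-coupling with retention later puts C9 cis to C3, as the cyclopentene needs. C3 is carried over unchanged.

**Step 2**
- Reactants: 3
- Product: 4 (2R,3Z)-4-iodo-2-methylhex-3-en-1-ol
- Conditions: TBAF, THF, 0 °C → rt
- Reagents that add atoms: none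
- Why: fluoride silyl deprotection leaves the vinyl iodide and the stereocentre untouched.

**Step 3**
- Reactants: 4; 5 2-(triphenylphosphoranylidene)propanal
- Product: 6 (2E,4S,5Z)-6-iodo-2,4-dimethylocta-2,5-dienal
- Conditions: 5 (2 equiv), TPAP (5 mol%), NMO, 4 Å MS, CH2Cl2, rt
- Reagents that add atoms: none
- Why: Ley tandem oxidation/Wittig traps the epimerisable α-methyl-β,γ-unsaturated aldehyde as it forms. The stabilised ylide gives the E-trisubstituted enal, which sets the C4=C5 geometry needed for the IMDA diene.

**Step 4**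
- Reactants: 6
- Product: 7 (2E,4S,5Z)-6-iodo-2,4-dimethylocta-2,5-dien-1-ol
- Conditions: NaBH4, MeOH, 0 °C
- Reagents that add atoms: none (hydride only)
- Why: chemoselective 1,2-reduction of the enal; the vinyl iodide and both alkenes survive.

**Step 5**
- Reactants: 7
- Product: 8 diethyl [(2E,4S,5Z)-6-iodo-2,4-dimethylocta-2,5-dien-1-yl]phosphonate
- Conditions: P(OEt)3, ZnI2, THF, reflux
- Reagents that add atoms: triethyl phosphite, CCOP(OCC)OCC
- Why: ZnI2-mediated Arbuzov-type substitution of a primary allylic alcohol converts it to the allylic phosphonate with retention of alkene geometry.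

**Step 6**
- Reactants: 8; 9 (3E,5E)-6-phenylhexa-3,5-dien-2-one (cinnamylideneacetone)
- Product: 10 (1E,3E,5E,7E,9S,10Z)-11-iodo-5,7,9-trimethyl-1-phenyltrideca-1,3,5,7,10-pentaene
- Conditions: 8, LDA, THF/DMPU, −78 → 0 °C; then 9, 0 °C → rt
- Reagents that add atoms: none
- Why: HWE olefination of the methyl ketone joins C6 to C7. The larger dienyl group ends up trans to C5, giving E as the major isomer (separated from Z by chromatography). The dienyl geometry is carried over from 9.

**Step 7**
- Reactants: 10; 11 methacrolein
- Product: 12 (2E,4Z,6S,7E,9E,11E,13E)-4-ethyl-2,6,8,10-tetramethyl-14-phenyltetradeca-2,4,7,9,11,13-hexaenal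
- Conditions: Pd(OAc)2 (5 mol%), n-Bu4NCl, NaHCO3, DMF, 60 °C
- Reagents that add atoms: none
- Why: Jeffery-type Heck coupling occurs at the CH2 terminus of methacrolein. Syn-insertion then β-H elimination gives the E-2-methylenal (CHO trans to C1), and the Z-vinyl iodide geometry is retained.

**Step 8**
- Reactants: 12
- Product: 13 (trans-fused IMDA adduct) 1-ethyl-3,4,6,7-tetramethyl-6-[(1E,3E)-4-phenylbuta-1,3-dien-1-yl]-3a,6,7,7a-tetrahydro-3H-indene-7-carbaldehyde, stereochemistry as in the compound list
- Conditions: toluene (5 mM), BHT, 110 °C, sealed tube, 24 h; then HPLC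
- Reagents that add atoms: none
- Why: the IMDA is suprafacial. The two outside substituents (C3 and the dienyl group) end up cis, and the E-enal puts CHO trans to C1. The endo-CHO/exo-tether transition state gives the trans ring fusion, and the C3 methyl sits anti to the forming C4–C9 bond, which selects the diene face.

**Step 9**
- Reactants: 13
- Product: 14 22-nor-zyggomphic acid B
- Conditions: NaClO2, NaH2PO4, 2-methyl-2-butene, t-BuOH/H2O, 0 °C → rt
- Reagents that add atoms: sodium chlorite, [O-]Cl=O
- Why: Pinnick oxidation converts the hindered quaternary aldehyde to the acid. There is no α-H, so no epimerisation, and the scavenger protects the polyene.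

## Compound list
1 | (S)-3-(tert-butyldimethylsilyloxy)-2-methylpropanal | O=C[C@@H](C)CO[Si](C)(C)C(C)(C)C | starting material
2 | n-propyltriphenylphosphonium bromide | CCC[P+](c1ccccc1)(c1ccccc1)c1ccccc1.[Br-] | starting material
3 | TBS ether of (2R,3Z)-4-iodo-2-methylhex-3-en-1-ol | CC/C(I)=C/[C@@H](C)CO[Si](C)(C)C(C)(C)C | intermediate
4 | (2R,3Z)-4-iodo-2-methylhex-3-en-1-ol | CC/C(I)=C/[C@@H](C)CO | intermediate
5 | 2-(triphenylphosphoranylidene)propanal | CC(=P(c1ccccc1)(c1ccccc1)c1ccccc1)C=O | starting material
6 | (2E,4S,5Z)-6-iodo-2,4-dimethylocta-2,5-dienal | CC/C(I)=C/[C@@H](C)/C=C(C)/C=O | intermediate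
7 | (2E,4S,5Z)-6-iodo-2,4-dimethylocta-2,5-dien-1-ol | CC/C(I)=C/[C@@H](C)/C=C(C)/CO | intermediate
8 | diethyl [(2E,4S,5Z)-6-iodo-2,4-dimethylocta-2,5-dien-1-yl]phosphonate | CC/C(I)=C/[C@@H](C)/C=C(C)/CP(=O)(OCC)OCC | intermediate
9 | (3E,5E)-6-phenylhexa-3,5-dien-2-one | CC(=O)/C=C/C=C/c1ccccc1 | starting material
10 | (1E,3E,5E,7E,9S,10Z)-11-iodo-5,7,9-trimethyl-1-phenyltrideca-1,3,5,7,10-pentaene | CC/C(I)=C/[C@@H](C)/C=C(C)/C=C(C)/C=C/C=C/c1ccccc1 | intermediate
11 | methacrolein | C=C(C)C=O | starting material
12 | (2E,4Z,6S,7E,9E,11E,13E)-4-ethyl-2,6,8,10-tetramethyl-14-phenyltetradeca-2,4,7,9,11,13-hexaenal | O=C/C(C)=C/C(CC)=C\[C@@H](C)/C=C(C)/C=C(C)/C=C/C=C/c1ccccc1 | intermediate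
13 | trans-fused IMDA aldehyde | CCC1=C[C@@H](C)[C@@H]2C(C)=C[C@](C)(/C=C/C=C/c3ccccc3)[C@](C)(C=O)[C@@H]12 | intermediate
14 | 22-nor-zyggomphic acid B | CCC1=C[C@@H](C)[C@@H]2C(C)=C[C@](C)(/C=C/C=C/c3ccccc3)[C@](C)(C(=O)O)[C@@H]12 | target

## Totals
Total steps: 9. Longest linear sequence: 9 steps, from 1.

## Three steps most likely to fail
1. **Step 8 (IMDA).** The cis- versus trans-fused selectivity is uncertain, and a competing [1,5]-H shift from C3–H in the (Z)-diene is possible.
   - Fallback: use a saturated-tether analogue with a C1 ketone (4-oxo-enal dienophile) and run the IMDA with Et2AlCl. Epimerise C9 α to the ketone to the trans-fused hydrindanone. Then build C1(Et)=C2 by enol triflate formation and Fe-catalysed EtMgBr coupling.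
2. **Step 6 (HWE).** The E/Z ratio at C6=C7 may be poor.
   - Fallback: form C5–C6 by Negishi coupling instead. Couple the E-dienylalane from Zr-catalysed carboalumination of (E)-PhCH=CH–CH=CH–C≡CH with an E-2-iodoalkene made from the C4 aldehyde by alkyne formation, methylation, and hydrozirconation/iodination.
3. **Step 7 (Heck).** The hindered trisubstituted vinyl iodide and the sensitive polyene may give low yield or alkene isomerisation.
   - Fallback: do I/Li exchange with t-BuLi and trap with DMF to give the (Z)-α-ethyl-enal. Then run a Wittig with ylide 5 to give 12.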